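Target and isomer of the product cannot share one order in reagent: at 15.0 h the oak run, charged 2 M of reagent, held 37% target and 36% isomer of the product, while the elm run, at 1 M, held 23% and 37%. Those two runs differ in substrate charge too, but the ash run, charged 1 M of substrate and 2 M of reagent, held 33% target and 34% isomer of the product at 15.0 h. The meeting began there.

| flask | substrate | reagent | remark | time |
|---|---|---|---|---|
| oak | 0.25 M | 2 M | run made earlier |  |
| ash | 1 M | 2 M | run made earlier |  |
| elm | 0.50 M | 1 M | run made earlier |  |
| flask | 0.50 M | 2.00 M |  | 20 h |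

| run | time / h | isomer of the product / % | target / % | substrate / % |
|---|---|---|---|---|
| oak | 1.00 | 1 | 9 | 85 |
| oak | 3.00 | 11 | 18 | 72 |
| oak | 6.00 | 17 | 26 | 56 |
| oak | 8.00 | 25 | 27 | 45 |
| oak | 12.0 | 34 | 34 | 33 |
| oak | 15.0 | 36 | 37 | 26 |
| ash | 1.33 | 0 | 9 | 82 |
| ash | 2.00 | 6 | 13 | 79 |
| ash | 4.00 | 11 | 20 | 66 |
| ash | 6.00 | 16 | 24 | 53 |
| ash | 10.0 | 22 | 28 | 39 |
| ash | 15.0 | 34 | 33 | 30 |
| elm | 1.33 | 6 | 5 | 86 |
| elm | 4.00 | 15 | 10 | 73 |
| elm | 8.00 | 22 | 19 | 53 |
| elm | 12.0 | 33 | 22 | 43 |
| elm | 15.0 | 37 | 23 | 34 |

(standard deviation of a reading: 2 percentage points)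



* ratio of isomer of the product to target at 8.0 min
* ratio of isomer of the product to target at 80 min
* ratio of isomer of the product to target at 20 h

The kineticist argued that target is first order in reagent and isomer of the product roughly zero order, so the ratio in which they are made, a selectivity factor, runs as B*/[reagent], where [reagent] is the reagent concentration. From oak and ash at 6.00 h, charge times isomer over target gives the reading B* = 1.32 M, the parity concentration: the reagent level at which the two products form equally fast. Elm, at its different charge, reads 1.50 M at 4.00 h, within scatter, she said.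

For this flask she therefore expected 0.660 at the charge. The ratio should lie under that at first, since oak showed 1% against 9% at 1.00 h. By 20.0 h it should stand above the 1.00 of oak and ash at 15.0 h, which she took as reagent falling.

The forecaster tabled 0.28, 0.35 and 1.2, holding that the “earliest points are noisy and lower”. The kineticist took those low early points as real.

The flask gave 0.0903, 0.445 and 1.11.

    2 reagent → self-condensation product (k = 0.0400 L mol⁻¹ h⁻¹)
    substrate + reagent → target (k = 0.0420 L mol⁻¹ h⁻¹)
    reagent + other conformer → isomer of the product (k = 1.30 L mol⁻¹ h⁻¹)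
    substrate ⇌ other conformer (K = 2.00, k = 0.0490 h⁻¹)

At 20.0 h the flask kept 18% of its reagent. B* over the mean of charge and remainder, 1.18 M, gives 1.12. The neighbour flask charged with 0.80 M of reagent kept 23%, a mean of 0.491 M, so B* gives 2.69; that neighbour flask stood lower, at 2.22.

The earlier runs and the new flask come from a simulation with constants of no real substance, noise included.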